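**Plan**

1. Numbering (azulene): C3 = tertiary carbinol, C3a (CH) and C8a (C–CH3) = ring fusion, C4 = ester carbon, C5=C6(CH3) = alkene, C7 and C8 = the two ring CH2 groups.
2. Retrosynthesis: cut the ester C–O last. Then cut C6–C7 and the ring-fusion bond C3a–C8a together, as a (4+3) union of a gold-activated allene (C7–C8–C8a) with the 2-oxydiene C3a=C4(O)–C5=C6. Allene and propenyl ketone go back to the methyl ketone and aldehyde from ozonolysis of (S)-terpinen-4-ol.
3. Enabling feature: C3a–C8a is shared by the five- and the seven-membered ring, and the chain C1–C2–C3 ties the allene terminus to the diene terminus, so both rings close at once from an open chain. The 1,3-related oxygens on C3 and C4 are bridged by a diisopropylsilylene (six-membered dioxasiline). This helper masks the enone as its dienol ether, protects the tertiary alcohol and fixes the reacting face; it is removed in step 9.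
4. Forward order: open the chiral-pool cyclohexene (ten skeletal carbons and the C3 stereocentre) → propenyl ketone → dioxasiline → allene → both carbocycles in one event → saturate C7=C8, desaturate C5–C6 → reduce C4 → ester.
5. Stereochemistry: C3 from terpinen-4-ol; C3a from the dioxasiline (attack anti to isopropyl); C8a from the exo mode of the cycloaddition (trans fusion); C4 from hydroxyl-directed hydride delivery.

Key step: step 7

Assumption: (S)-terpinen-4-ol is used in enantiomerically pure form (commercial material upgraded if necessary); it is the only source of chirality.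

**Step 1**
Reactants: 1 (S)-terpinen-4-ol
Product: 3 (3S)-3-hydroxy-6-oxo-3-(propan-2-yl)heptanal, via secondary ozonide 2 (not isolated)
Conditions: O3, CH2Cl2, −78 °C; then Me2S, −78 °C → rt; used crude
Reagents that add atoms: ozone, [O-][O+]=O
Why: Ozonolysis with reductive work-up (Criegee mechanism) cleaves the only C=C bond, a tertiary homoallylic alcohol should give a usable β-hydroxy aldehyde under these neutral conditions, and the carbinol stereocentre is not touched.

**Step 2**
Reactants: 3 (3S)-3-hydroxy-6-oxo-3-(propan-2-yl)heptanal; 4 (E)-1-bromoprop-1-ene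
Product: 5 (5S,8E)-5,7-dihydroxy-5-(propan-2-yl)dec-8-en-2-one (both C7 epimers)
Conditions: CrCl2 (6 equiv), NiCl2 (2 mol %), DMSO, rt
Reagents that add atoms: none
Why: Nozaki–Hiyama–Kishi coupling, in which the alkenylchromium species adds to the aldehyde only, tolerates the methyl ketone and the free tertiary alcohol and keeps the E geometry; the new carbinol epimers converge in step 3.

**Step 3**
Reactants: 5 (5S,8E)-5,7-dihydroxy-5-(propan-2-yl)dec-8-en-2-one
Product: 6 (5S,8E)-5-hydroxy-5-(propan-2-yl)dec-8-ene-2,7-dione
Conditions: Dess–Martin periodinane, pyridine, CH2Cl2, 0 °C → rt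
Reagents that add atoms: none
Why: Dess–Martin oxidation can only act on the secondary allylic alcohol (the other hydroxyl is tertiary) and should give the β-hydroxy enone under non-basic conditions that avoid retro-aldol cleavage.

**Step 4**
Reactants: 6 (5S,8E)-5-hydroxy-5-(propan-2-yl)dec-8-ene-2,7-dione
Product: 8 4-[(4R)-2,2,4-tri(propan-2-yl)-6-[(1E)-prop-1-en-1-yl]-4H-1,3,2-dioxasilin-4-yl]butan-2-one, via silyl triflate 7 (not isolated)
Conditions: iPr2Si(OTf)2 (1.05 equiv), 2,6-lutidine, CH2Cl2, −78 → 0 °C; then Et3N, 0 °C
Reagents that add atoms: diisopropylsilyl bis(trifluoromethanesulfonate), CC(C)[Si](OS(=O)(=O)C(F)(F)F)(OS(=O)(=O)C(F)(F)F)C(C)C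
Why: O-silylation of the tertiary alcohol followed by ring-closing enol silylation (soft enolisation at the α'-CH2) should give the six-membered cyclic silylene enol ether of the 1,3-related hydroxy ketone; the remote methyl ketone could only give a seven-membered ring and stays free.

**Step 5**
Reactants: 8 the dioxasilinyl butanone
Product: 10 methyl 3-methyl-5-[(4R)-2,2,4-tri(propan-2-yl)-6-[(1E)-prop-1-en-1-yl]-4H-1,3,2-dioxasilin-4-yl]pent-1-yn-3-yl carbonate (both carbinol epimers), via lithium alkoxide 9 (not isolated)
Conditions: HC≡CLi (from acetylene and n-BuLi, 3 equiv), THF, −78 °C; then ClCO2Me, −78 → 0 °C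
Reagents that add atoms: lithium acetylide, [Li+].[C-]#C; methyl chloroformate, COC(=O)Cl
Why: 1,2-Addition of the acetylide to the methyl ketone and in situ O-acylation of the tertiary alkoxide; the hindered silyl dienol ether, which masks the enone, should survive at −78 °C.

**Step 6**
Reactants: 10 the propargylic methyl carbonate
Product: 11 (4R)-4-(3-methylpenta-3,4-dien-1-yl)-2,2,4-tri(propan-2-yl)-6-[(1E)-prop-1-en-1-yl]-4H-1,3,2-dioxasiline
Conditions: Pd2(dba)3·CHCl3 (2.5 mol %), PBu3 (10 mol %), HCO2H, Et3N, THF, rt
Reagents that add atoms: none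
Why: Palladium-catalysed formate hydrogenolysis of a 3-(methoxycarbonyloxy)-1-alkyne: SN2' oxidative addition to zerovalent palladium gives an allenylpalladium formate that loses CO2 and delivers hydride to the alkyne terminus, which should give the 1,1-disubstituted allene; the buffered medium spares the silyl enol ether.

**Step 7**
Reactants: 11 the allene-tethered siloxydiene
Product: 12 (3R,3aS,6R,8aR)-6,8a-dimethyl-3-(propan-2-yl)-1,2,3,3a,6,8a-hexahydroazulene-3,4-diol as its cyclic O3,O4-diisopropylsilanediyl ether (C4=C5 silyl enol ether, C7=C8 alkene, trans ring fusion)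
Conditions: (IPr)AuCl (5 mol %), AgSbF6 (5 mol %), 2,6-di-tert-butyl-4-methylpyridine (10 mol %), 4 Å MS, CH2Cl2, −20 → 0 °C (IPr = 1,3-bis(2,6-diisopropylphenyl)imidazol-2-ylidene)
Reagents that add atoms: none
Why: Cationic monovalent gold binds the allene and generates a gold-bound allyl cation whose positive end is the tertiary carbon C8a; this C3 unit adds across the termini of the C3a=C4–C5=C6 siloxydiene (concerted, or C3a–C8a first and then C6–C7) to give a cycloheptenyl gold carbene at C8, which ends by 1,2-hydride shift from C7 and loss of gold, leaving the C7=C8 alkene and the C4=C5 silyl enol ether. The closest known reaction type is the gold- or platinum-catalysed intramolecular allene–diene (4+3) cycloaddition that converts allene-tethered dienes into trans-fused hydroazulenes, applied here to a 2-siloxydiene and an allene that carries its two substituents on the tethered carbon. The cyclopentane closes through the three-atom tether by bonding of the two termini (5-exo with respect to the allyl unit), and the cycloheptadiene closes as the (4+3) union, in the stepwise picture a 7-endo attack of the vinylgold CH2 on the siloxyallyl cation terminus C6. C3a is controlled by the dioxasiline, because the allyl cation can reach the enol ether carbon only from the face on which the tether leaves the ring sp3 carbon, anti to isopropyl, which places O3 and C4 cis on the new five-membered ring; C8a is controlled by the extended (exo) arrangement that keeps the ligated gold at C8 away from the diene and gives the trans fusion with the angular methyl cis to C4; C6 follows from suprafacial addition to the (E)-propenyl terminus and is erased in step 9. The step needs (4+3) over ring contraction to a (4+2) product and over protodemetalation after the first bond: the quaternary C8a leaves only the C7 hydrogens for the 1,2-shift, the strongly donating carbene ligand favours hydride over alkyl shift, and aprotic, base-buffered conditions keep silylene and vinylgold intact.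

**Step 8**
Reactants: 12 the tricyclic diene
Product: 13 the 7,8-dihydro derivative of 12, (3R,3aS,6R,8aS)-configured cyclic diisopropylsilylene enol ether with C4=C5 as the only C=C bond
Conditions: H2 (5 bar), RhCl(PPh3)3 (10 mol %), benzene, rt
Reagents that add atoms: none
Why: Homogeneous hydrogenation with RhCl(PPh3)3 should reduce the cis-disubstituted C7=C8 alkene and leave the trisubstituted, oxygen-bearing enol ether; no stereocentre is formed.

**Step 9**
Reactants: 13 the tricyclic silyl enol ether
Product: 15 (3R,3aR,8aS)-3-hydroxy-6,8a-dimethyl-3-(propan-2-yl)-2,3,3a,7,8,8a-hexahydroazulen-4(1H)-one, via silanol enone 14 (not isolated)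
Conditions: Pd(OAc)2 (15 mol %), O2 (1 atm), DMSO, 50 °C; then HF·pyridine, THF, 0 °C
Reagents that add atoms: none
Why: Aerobic Saegusa–Ito oxidation, in which the palladium enolate at C5 can undergo β-hydride elimination only toward C6 and so should give the C5=C6 enone while silicon remains on O3 as a silanol; fluoride then frees the tertiary alcohol without base, so C3a is not epimerised.

**Step 10**
Reactants: 15 the β-hydroxy enone
Product: 16 (3R,3aS,4S,8aS)-6,8a-dimethyl-3-(propan-2-yl)-1,2,3,3a,4,7,8,8a-octahydroazulene-3,4-diol
Conditions: Me4NBH(OAc)3 (5 equiv), MeCN/AcOH (1:1), −30 °C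
Reagents that add atoms: none
Why: Evans–Saksena reduction, in which the C3 hydroxyl exchanges onto boron and delivers hydride intramolecularly to the carbonyl face on its own side (also the side of the angular methyl), which should give the 3,4-trans diol with 4S by 1,2-reduction of the enone.

**Step 11**
Reactants: 16 the diol; 17 4-methoxybenzoyl chloride
Product: 18 (3R,3aS,4S,8aS)-3-hydroxy-6,8a-dimethyl-3-(propan-2-yl)-1,2,3,3a,4,7,8,8a-octahydroazulen-4-yl 4-methoxybenzoate (target)
Conditions: Et3N, DMAP (10 mol %), CH2Cl2, 0 °C → rt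
Reagents that add atoms: none
Why: DMAP-catalysed acylation should esterify only the secondary allylic alcohol, since the tertiary alcohol is flanked by isopropyl and the ring fusion; no stereocentre is affected.

**Compound list**

1 | (S)-terpinen-4-ol, (1S)-4-methyl-1-(propan-2-yl)cyclohex-3-en-1-ol | CC1=CC[C@](O)(C(C)C)CC1 | starting material
2 | secondary ozonide of 1 (1,2,4-trioxolane across the former C=C) | CC12CC[C@@](O)(C(C)C)CC(OO1)O2 | intermediate (not isolated)
3 | (3S)-3-hydroxy-6-oxo-3-(propan-2-yl)heptanal | O=CC[C@](O)(C(C)C)CCC(C)=O | intermediate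
4 | (E)-1-bromoprop-1-ene | C/C=C/Br | starting material
5 | (5S,8E)-5,7-dihydroxy-5-(propan-2-yl)dec-8-en-2-one, C7 epimers | C/C=C/C(O)C[C@](O)(C(C)C)CCC(C)=O | intermediate
6 | (5S,8E)-5-hydroxy-5-(propan-2-yl)dec-8-ene-2,7-dione | C/C=C/C(=O)C[C@](O)(C(C)C)CCC(C)=O | intermediate
7 | O5-[diisopropyl(trifluoromethanesulfonyloxy)silyl] ether of 6 | C/C=C/C(=O)C[C@](O[Si](OS(=O)(=O)C(F)(F)F)(C(C)C)C(C)C)(C(C)C)CCC(C)=O | intermediate (not isolated)
8 | 4-[(4R)-2,2,4-tri(propan-2-yl)-6-[(1E)-prop-1-en-1-yl]-4H-1,3,2-dioxasilin-4-yl]butan-2-one | C/C=C/C1=C[C@](C(C)C)(CCC(C)=O)O[Si](C(C)C)(C(C)C)O1 | intermediate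
9 | lithium alkoxide of the ethynyl carbinol from 8 | C/C=C/C1=C[C@](C(C)C)(CCC(C)(C#C)[O-])O[Si](C(C)C)(C(C)C)O1.[Li+] | intermediate (not isolated)
10 | methyl 3-methyl-5-[(4R)-2,2,4-tri(propan-2-yl)-6-[(1E)-prop-1-en-1-yl]-4H-1,3,2-dioxasilin-4-yl]pent-1-yn-3-yl carbonate, carbinol epimers | C/C=C/C1=C[C@](C(C)C)(CCC(C)(C#C)OC(=O)OC)O[Si](C(C)C)(C(C)C)O1 | intermediate
11 | (4R)-4-(3-methylpenta-3,4-dien-1-yl)-2,2,4-tri(propan-2-yl)-6-[(1E)-prop-1-en-1-yl]-4H-1,3,2-dioxasiline | C/C=C/C1=C[C@](C(C)C)(CCC(C)=C=C)O[Si](C(C)C)(C(C)C)O1 | intermediate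
12 | (3R,3aS,6R,8aR)-6,8a-dimethyl-3-(propan-2-yl)-1,2,3,3a,6,8a-hexahydroazulene-3,4-diol cyclic O3,O4-diisopropylsilanediyl ether | CC(C)[Si]1(C(C)C)OC2=C[C@H](C)C=C[C@@]3(C)CC[C@@](O1)(C(C)C)[C@H]23 | intermediate
13 | 7,8-dihydro derivative of 12, (3R,3aS,6R,8aS) | CC(C)[Si]1(C(C)C)OC2=C[C@H](C)CC[C@@]3(C)CC[C@@](O1)(C(C)C)[C@H]23 | intermediate
14 | (3R,3aR,8aS)-3-{[hydroxydi(propan-2-yl)silyl]oxy}-6,8a-dimethyl-3-(propan-2-yl)-2,3,3a,7,8,8a-hexahydroazulen-4(1H)-one | O=C1C=C(C)CC[C@@]2(C)CC[C@@](O[Si](O)(C(C)C)C(C)C)(C(C)C)[C@H]12 | intermediate (not isolated)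
15 | (3R,3aR,8aS)-3-hydroxy-6,8a-dimethyl-3-(propan-2-yl)-2,3,3a,7,8,8a-hexahydroazulen-4(1H)-one | O=C1C=C(C)CC[C@@]2(C)CC[C@@](O)(C(C)C)[C@H]12 | intermediate
16 | (3R,3aS,4S,8aS)-6,8a-dimethyl-3-(propan-2-yl)-1,2,3,3a,4,7,8,8a-octahydroazulene-3,4-diol | O[C@H]1C=C(C)CC[C@@]2(C)CC[C@@](O)(C(C)C)[C@H]12 | intermediate
17 | 4-methoxybenzoyl chloride | COc1ccc(C(=O)Cl)cc1 | starting material
18 | (3R,3aS,4S,8aS)-3-hydroxy-6,8a-dimethyl-3-(propan-2-yl)-1,2,3,3a,4,7,8,8a-octahydroazulen-4-yl 4-methoxybenzoate | COc1ccc(C(=O)O[C@H]2C=C(C)CC[C@@]3(C)CC[C@@](O)(C(C)C)[C@H]23)cc1 | target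

Total step count: 11
Longest linear sequence: 11 steps

**Steps most likely to fail**

1. Step 7. What may go wrong: loss of the silylene or protodemetalation after the first carbon–carbon bond, so that only the five-membered ring forms; ring contraction of the gold carbene by alkyl shift; or poor control of the ring fusion. Fallback with a sulfur-stabilised allyl cation in place of the allene: it sets out from 8. Addition of 1-(phenylthio)vinyllithium (from phenyl vinyl sulfide and s-BuLi, THF, −78 °C) to the methyl ketone gives the tertiary 2-(phenylthio)allylic alcohol F1. Tf2O and 2,6-lutidine in CH2Cl2 at −78 °C ionise it to a vinylthionium ion, which should undergo the intramolecular (4+3) cycloaddition with the same dioxasiline diene and, after loss of a proton from C7, give the C8-phenylthio vinyl sulfide F2. Raney Ni in THF/acetone then removes sulfur and saturates C7–C8 in one operation. The fallback comes back to the route at 13.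

2. Step 10. What may go wrong: slow exchange of the hindered tertiary hydroxyl onto boron, so that undirected hydride attack from the face anti to the angular methyl competes and facial selectivity is lost. Fallback by inversion instead of direction: it sets out from 15. NaBH4 with CeCl3·7H2O in MeOH at −78 °C should deliver hydride anti to the angular methyl and give the C4-epimeric diol F3, (3R,3aS,4R,8aS). Mitsunobu esterification with 4-methoxybenzoic acid (PPh3, DIAD, toluene, 0 °C → rt) inverts C4 and installs the ester in the same operation. The fallback comes back to the route at 18.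

3. Step 8. What may go wrong: sluggish hydrogenation of the alkene next to the quaternary carbon, with competing saturation or hydrolysis of the enol ether. Fallback by redox-neutral isomerisation instead of reduction and reoxidation: it sets out from 12. RuHCl(CO)(PPh3)3 (5 mol %) in toluene at 80 °C should move the C7=C8 double bond into conjugation with the enol ether, since the only hydrogen available for β-elimination is the doubly allylic one at C6, giving the conjugated 4-siloxy-4,6-diene F4. Aqueous HF in MeCN then cleaves the silylene with protonation at C7. The fallback comes back to the route at 15, replacing steps 8 and 9.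

**Further compounds**

F1 | step 7 | 3-methyl-2-(phenylsulfanyl)-5-[(4R)-2,2,4-tri(propan-2-yl)-6-[(1E)-prop-1-en-1-yl]-4H-1,3,2-dioxasilin-4-yl]pent-1-en-3-ol | C/C=C/C1=C[C@](C(C)C)(CCC(C)(O)C(=C)Sc2ccccc2)O[Si](C(C)C)(C(C)C)O1
F2 | step 7 | 8-(phenylsulfanyl) analogue of 12 (C7=C8 vinyl sulfide, cyclic diisopropylsilylene enol ether) | CC(C)[Si]1(C(C)C)OC2=C[C@H](C)C=C(Sc4ccccc4)[C@@]3(C)CC[C@@](O1)(C(C)C)[C@H]23
F3 | step 10 | (3R,3aS,4R,8aS)-6,8a-dimethyl-3-(propan-2-yl)-1,2,3,3a,4,7,8,8a-octahydroazulene-3,4-diol | O[C@@H]1C=C(C)CC[C@@]2(C)CC[C@@](O)(C(C)C)[C@H]12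
F4 | step 8 | (3R,3aS,8aR)-6,8a-dimethyl-3-(propan-2-yl)-1,2,3,3a,8,8a-hexahydroazulene-3,4-diol cyclic O3,O4-diisopropylsilanediyl ether (C4=C5 and C6=C7) | CC(C)[Si]1(C(C)C)OC2=CC(C)=CC[C@@]3(C)CC[C@@](O1)(C(C)C)[C@H]23
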